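You charge 1.7 M of starting material and 0.0850 M of protic impurity, and no gas is dissolved at first.

starting material 1.7 M; gas phase 200 mM (held); protic impurity 0.0850 M; catalyst 0.2 mol%; time 1.0 min

    gas phase ⇌ dissolved gas, rate k1*(csat - [dissolved gas]) (k1 = 0.261 /s, csat = 200 mM)
    starting material + dissolved gas + catalyst → catalyst + target (k2 = 365 /M²/s)
    dissolved gas → decomposition product (k3 = 1.49 × 10⁻⁴ /s)
    starting material + protic impurity → quenched substrate (k4 = 1.11 /M/s)
    dissolved gas + catalyst ⇌ idle complex, settled at all times (K5 = 1.3 /M)

* target at 1.0 min, in percent of the starting material charged
* concentration of dissolved gas in solution at 1.0 min, in percent of saturation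

The impurity's half-life against the starting material is 0.367 s, shorter than the transfer time 1/k1 of 3.83 s. So it takes its own amount first and leaves a demand D = 1.61 M, which caps the target at 95.0%.

With the other concentrations as charged, step 2 consumes dissolved gas, B, with a half-life of 0.33 s, shorter than the transfer's 2.66 s, so early in the run gas entry is the rate-limiting step. Replace the falling substrate curve by its mean, 0.805 M. The catalyst charged then removes B at 1.00 /s. Balancing that against transfer gives a mean B of 41.3 mM.

Now define Φ = 1.54, the gas delivered at this mean rate during the run, divided by D. It exceeds one, so on this reckoning the substrate finishes near 0.650 min and I expect 95.0% target.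

To test the mean, use the full demand or a quarter of it instead: Φ becomes 1.72 or 1.28, still above one. The gas needs a further step: refilling at k1 after 0.650 min gives 99.6% of saturation.

The forecast gives 94.8% and 97.5%, lower on the gas than my figure: “With the substrate almost gone, gas demand collapses”. The simulation gives 94.6% and 94.3%.

At 0.500 min, Φ gives 73.1% target, and this flask holds 70.5%. At 1.0 min, 0.39% of the starting material remains, and the gas stands 5.3 percentage points below my figure. This flask is not yet at rest. By 10.0 min the target stands at 95.0% against 94.6%, but dissolved gas rises from 0.189 M to 0.200 M, and decomposition product from 7.61 × 10⁻⁴ M to 0.0168 M.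

For a reading of the same flask at 15 s, Φ shrinks to 0.385, below one, which predicts 36.5% target. The simulation gives 37.5%, with 58% of the starting material left.

(The rate constants are invented.)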